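**Plan**

1. Locants: the upper 2,3-dihydrobenzofuran is unprimed (dihydrofuran ring A = O1, C2, C3, C3a, C7a; benzo ring B); the lower one is primed (dihydrofuran ring C; benzo ring D).
2. Retrosynthetic cuts, in order: all O–benzyl bonds; C2–C3 of ring A (carbene C–H insertion); C3–C6′ (aryllithium plus nitrile); C2′–C3′ of ring C (same insertion); C3′–aryl; the alkene–ring B bond (Heck); the aryl C–O bonds of rings B and D (SNAr).
3. Forward: ring C is closed first (step 4), the two halves are joined at C3 (step 7), ring A is closed last (step 8), and one global deprotection follows (step 9); all six benzene rings are bought.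
4. Enabling feature: C2–H of ring A is a benzylic C–H flanked by O1 and the 4-oxyphenyl ring and lies 1,5 to C3, while C3 carries two aryl groups (C3a of ring B, C6′ of ring D) and can therefore be a diaryl (donor/donor) carbene. Ring B is symmetric about its C3a···C6 axis, so its two oxygens are equivalent before the insertion and the unused O–CH2–aryl group protects O4.
5. Stereochemistry: C3 and C3′ come from the chiral dirhodium catalyst (cis rings, 2R,3S and 2′R,3′S); C2 and C2′ are then funnelled to the trans configuration (2S, 2′S) by reversible acid ionisation of the O–C2 bonds in the last step; the (E)-alkene comes from the Heck reaction.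

Key step: step 8

Assumption: one enantiomer of Rh2(PTAD)4, dirhodium tetrakis[(1-adamantyl)(phthalimido)acetate], is taken to give the S configuration at the carbene carbon; the sense of induction in steps 4 and 8 is to be established on the first run of each.

**Route**

Step 1
Reactants: 1 2,4-bis(benzyloxy)benzaldehyde
Product: 2 [2,4-bis(benzyloxy)phenyl]methanol
Conditions: NaBH4, MeOH/THF, 0 °C
Reagents that add atoms: none
Why: Borohydride reduction of an aryl aldehyde is chemoselective and should give the benzylic alcohol without touching the benzyl ethers.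

Step 2
Reactants: 3 4-bromo-2,6-difluorobenzonitrile; 2 [2,4-bis(benzyloxy)phenyl]methanol (2.1 equiv)
Product: 4 4-bromo-2,6-bis{[2,4-bis(benzyloxy)phenyl]methoxy}benzonitrile
Conditions: NaH, THF/DMF, 0 to 50 °C
Reagents that add atoms: none
Why: Double nucleophilic aromatic substitution (addition–elimination) by the sodium alkoxide of 2 should replace both fluorides, which are activated by the ortho nitrile and are far better leaving groups in this mechanism than the para bromide that is kept as the later lithiation site.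

Step 3
Reactants: 5 1,3-bis(benzyloxy)-5-bromobenzene; 4 4-bromo-2,6-bis{[2,4-bis(benzyloxy)phenyl]methoxy}benzonitrile
Product: 8 (4-bromo-2,6-bis{[2,4-bis(benzyloxy)phenyl]methoxy}phenyl)[3,5-bis(benzyloxy)phenyl]methanone hydrazone, via [3,5-bis(benzyloxy)phenyl]lithium 6 (not isolated), via N-H ketimine of the same diaryl ketone 7 (not isolated)
Conditions: n-BuLi, THF, −78 °C; add 4, −78 to −20 °C; AcOH, then N2H4·H2O, EtOH, 70 °C, under Ar
Reagents that add atoms: hydrazine monohydrate, NN.O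
Why: Bromine–lithium exchange on 5, addition of aryllithium 6 to the nitrile of 4 (at −78 °C this is expected to outrun exchange with the aryl bromide of 4) and acid-assisted transimination of N–H ketimine 7 by hydrazine should give the hydrazone directly, which avoids condensing hydrazine with a hindered 2,6-dialkoxybenzophenone.

Step 4
Reactants: 8 (4-bromo-2,6-bis{[2,4-bis(benzyloxy)phenyl]methoxy}phenyl)[3,5-bis(benzyloxy)phenyl]methanone hydrazone
Product: 10 (2R,3S)-6-bromo-2-[2,4-bis(benzyloxy)phenyl]-4-{[2,4-bis(benzyloxy)phenyl]methoxy}-3-[3,5-bis(benzyloxy)phenyl]-2,3-dihydro-1-benzofuran (2,3-cis), via diaryldiazomethane 9 (not isolated)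
Conditions: MnO2, CH2Cl2, 0 °C, filter; Rh2(PTAD)4 (1 mol %) of the handedness that delivers (2R,3S)-10, CH2Cl2, −20 °C to rt
Reagents that add atoms: none
Why: Hydrazone dehydrogenation to diaryldiazomethane 9 followed by enantioselective intramolecular 1,5 C–H insertion of the derived donor/donor dirhodium carbene into one of the two equivalent O–CH2–aryl groups should close ring C, with C3′ (S) set by the chiral carboxylate ligands and C2′ formed cis to it (R), while the second benzylic ether is left as the protecting group of O4′ and the aryl bromide is untouched.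

Step 5
Reactants: 3 4-bromo-2,6-difluorobenzonitrile; 11 [4-(benzyloxy)phenyl]methanol (2.1 equiv)
Product: 12 4-bromo-2,6-bis{[4-(benzyloxy)phenyl]methoxy}benzonitrile
Conditions: NaH, THF/DMF, 0 to 50 °C
Reagents that add atoms: none
Why: The same double nucleophilic aromatic substitution of the two nitrile-activated fluorides by a benzylic alkoxide should install both 4-(benzyloxy)benzyl ethers, one of which later supplies C2 with its aryl group and the other of which protects O4.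

Step 6
Reactants: 12 4-bromo-2,6-bis{[4-(benzyloxy)phenyl]methoxy}benzonitrile; 13 1-(benzyloxy)-4-ethenylbenzene
Product: 14 2,6-bis{[4-(benzyloxy)phenyl]methoxy}-4-{(E)-2-[4-(benzyloxy)phenyl]ethenyl}benzonitrile
Conditions: Pd(OAc)2 (5 mol %), P(o-tol)3, Et3N, DMF, 100 °C
Reagents that add atoms: none
Why: Heck reaction, in which oxidative addition of zerovalent palladium into the C–Br bond activated by the para nitrile, syn carbopalladation of the styrene at its terminal carbon and syn β-hydride elimination should give the (E)-stilbene.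

Step 7
Reactants: 10 (2R,3S)-6-bromo-2-[2,4-bis(benzyloxy)phenyl]-4-{[2,4-bis(benzyloxy)phenyl]methoxy}-3-[3,5-bis(benzyloxy)phenyl]-2,3-dihydro-1-benzofuran; 14 2,6-bis{[4-(benzyloxy)phenyl]methoxy}-4-{(E)-2-[4-(benzyloxy)phenyl]ethenyl}benzonitrile
Product: 17 [(2R,3S)-2-[2,4-bis(benzyloxy)phenyl]-4-{[2,4-bis(benzyloxy)phenyl]methoxy}-3-[3,5-bis(benzyloxy)phenyl]-2,3-dihydro-1-benzofuran-6-yl](2,6-bis{[4-(benzyloxy)phenyl]methoxy}-4-{(E)-2-[4-(benzyloxy)phenyl]ethenyl}phenyl)methanone hydrazone, via C6′ aryllithium 15 (not isolated), via N-H ketimine 16 (not isolated)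
Conditions: n-BuLi, THF, −78 °C; add 14, −78 to −20 °C; AcOH, then N2H4·H2O, EtOH, 70 °C, under Ar
Reagents that add atoms: hydrazine monohydrate, NN.O
Why: Bromine–lithium exchange at C6′ of 10 is much faster at −78 °C than deprotonation at C2′ or C3′, and aryllithium 15 should add to the nitrile of 14 to give, after protonation and transimination with hydrazine, the hydrazone in which the future C3 already carries both of its aryl groups.

Step 8
Reactants: 17 [(2R,3S)-2-[2,4-bis(benzyloxy)phenyl]-4-{[2,4-bis(benzyloxy)phenyl]methoxy}-3-[3,5-bis(benzyloxy)phenyl]-2,3-dihydro-1-benzofuran-6-yl](2,6-bis{[4-(benzyloxy)phenyl]methoxy}-4-{(E)-2-[4-(benzyloxy)phenyl]ethenyl}phenyl)methanone hydrazone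
Product: 19 (2R,3S)-2-[4-(benzyloxy)phenyl]-4-{[4-(benzyloxy)phenyl]methoxy}-6-{(E)-2-[4-(benzyloxy)phenyl]ethenyl}-3-[(2R,3S)-2-[2,4-bis(benzyloxy)phenyl]-4-{[2,4-bis(benzyloxy)phenyl]methoxy}-3-[3,5-bis(benzyloxy)phenyl]-2,3-dihydro-1-benzofuran-6-yl]-2,3-dihydro-1-benzofuran (both rings 2,3-cis), via diaryldiazomethane 18 (not isolated)
Conditions: MnO2, CH2Cl2, 0 °C, filter; slow addition to Rh2(PTAD)4 (2 mol %, the enantiomer that delivers S at C3), CH2Cl2 (high dilution), −20 °C to rt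
Reagents that add atoms: none
Why: MnO2 dehydrogenates the hydrazone to diaryldiazomethane 18, which loses N2 on the dirhodium tetracarboxylate to give a donor/donor carbene at C3, and this carbene inserts into a C–H bond of the O–CH2–aryl group on the neighbouring ring B oxygen (hydride shift to C3 through a five-membered transition state with C2–C3 bond formation on the metal). The closest known reaction type is the enantioselective intramolecular C–H insertion of donor/donor dirhodium carbenes generated from hydrazones of 2-(benzyloxy)benzophenones, which gives cis-2,3-diaryl-2,3-dihydrobenzofurans. Ring A (O1, C2, C3, C3a, C7a) is closed by the C2–C3 bond in a 1,5 C–H insertion, which in its stepwise limit is a 5-endo-trig attack of the rhodium-bound C3 on the oxocarbenium carbon C2. C3 (S) is set by the chiral carboxylate ligands of Rh2(PTAD)4, which should override the remote centres C2′ and C3′, and C2 is formed cis to it (R) because hydride transfer and C–C closure take place on the same face; C2 is corrected to S in step 9. The step needs site selectivity, secured because the two O–CH2–aryl groups of ring B are interchanged by rotation about the C3–C3a bond and no other C–H bond lies 1,5 to the carbene, and chemoselectivity over cyclopropanation of the stilbene and over azine formation, secured by the low electrophilicity of a diaryl carbene, the intramolecular geometry and high dilution. The C–H bond that is broken is flanked by oxygen and a 4-alkoxyphenyl ring and is therefore among the most hydridic, which favours the insertion over all bimolecular paths.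

Step 9
Reactants: 19 (2R,3S)-2-[4-(benzyloxy)phenyl]-4-{[4-(benzyloxy)phenyl]methoxy}-6-{(E)-2-[4-(benzyloxy)phenyl]ethenyl}-3-[(2R,3S)-2-[2,4-bis(benzyloxy)phenyl]-4-{[2,4-bis(benzyloxy)phenyl]methoxy}-3-[3,5-bis(benzyloxy)phenyl]-2,3-dihydro-1-benzofuran-6-yl]-2,3-dihydro-1-benzofuran
Product: 20 (2S,3S)-3-[(2S,3S)-2-(2,4-dihydroxyphenyl)-3-(3,5-dihydroxyphenyl)-4-hydroxy-2,3-dihydro-1-benzofuran-6-yl]-2-(4-hydroxyphenyl)-6-[(E)-2-(4-hydroxyphenyl)ethenyl]-2,3-dihydro-1-benzofuran-4-ol (CNP0118407.1)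
Conditions: BCl3 (excess), C6HMe5, CH2Cl2, −78 to 0 °C; MeOH quench
Reagents that add atoms: none
Why: Lewis acid ether cleavage, in which BCl3 should cleave the nine benzyl ethers and the two spare benzylic ethers on O4 and O4′ with pentamethylbenzene trapping the benzylic cations, and the same acid reversibly ionises the O1–C2 and O1′–C2′ bonds to para-oxybenzyl cations, so that both cis rings should relax to the more stable trans rings (C2 and C2′ from R to S) while C3, C3′ and the (E)-alkene are untouched.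

**Compound list**

1 | 2,4-bis(benzyloxy)benzaldehyde | O=Cc1ccc(OCc2ccccc2)cc1OCc1ccccc1 | starting material
2 | [2,4-bis(benzyloxy)phenyl]methanol | OCc1ccc(OCc2ccccc2)cc1OCc1ccccc1 | intermediate
3 | 4-bromo-2,6-difluorobenzonitrile | N#Cc1c(F)cc(Br)cc1F | starting material
4 | 4-bromo-2,6-bis{[2,4-bis(benzyloxy)phenyl]methoxy}benzonitrile | N#Cc1c(OCc2ccc(OCc3ccccc3)cc2OCc2ccccc2)cc(Br)cc1OCc1ccc(OCc2ccccc2)cc1OCc1ccccc1 | intermediate
5 | 1,3-bis(benzyloxy)-5-bromobenzene | Brc1cc(OCc2ccccc2)cc(OCc2ccccc2)c1 | starting material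
6 | [3,5-bis(benzyloxy)phenyl]lithium | [Li]c1cc(OCc2ccccc2)cc(OCc2ccccc2)c1 | intermediate
7 | (4-bromo-2,6-bis{[2,4-bis(benzyloxy)phenyl]methoxy}phenyl)[3,5-bis(benzyloxy)phenyl]methanimine | N=C(c1cc(OCc2ccccc2)cc(OCc2ccccc2)c1)c1c(OCc2ccc(OCc3ccccc3)cc2OCc2ccccc2)cc(Br)cc1OCc1ccc(OCc2ccccc2)cc1OCc1ccccc1 | intermediate
8 | (4-bromo-2,6-bis{[2,4-bis(benzyloxy)phenyl]methoxy}phenyl)[3,5-bis(benzyloxy)phenyl]methanone hydrazone | NN=C(c1cc(OCc2ccccc2)cc(OCc2ccccc2)c1)c1c(OCc2ccc(OCc3ccccc3)cc2OCc2ccccc2)cc(Br)cc1OCc1ccc(OCc2ccccc2)cc1OCc1ccccc1 | intermediate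
9 | 5-bromo-2-{diazo[3,5-bis(benzyloxy)phenyl]methyl}-1,3-bis{[2,4-bis(benzyloxy)phenyl]methoxy}benzene | [N-]=[N+]=C(c1cc(OCc2ccccc2)cc(OCc2ccccc2)c1)c1c(OCc2ccc(OCc3ccccc3)cc2OCc2ccccc2)cc(Br)cc1OCc1ccc(OCc2ccccc2)cc1OCc1ccccc1 | intermediate
10 | (2R,3S)-6-bromo-2-[2,4-bis(benzyloxy)phenyl]-4-{[2,4-bis(benzyloxy)phenyl]methoxy}-3-[3,5-bis(benzyloxy)phenyl]-2,3-dihydro-1-benzofuran (2,3-cis) | Brc1cc(OCc2ccc(OCc3ccccc3)cc2OCc2ccccc2)c2c(c1)O[C@@H](c1ccc(OCc3ccccc3)cc1OCc1ccccc1)[C@H]2c1cc(OCc2ccccc2)cc(OCc2ccccc2)c1 | intermediate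
11 | [4-(benzyloxy)phenyl]methanol | OCc1ccc(OCc2ccccc2)cc1 | starting material
12 | 4-bromo-2,6-bis{[4-(benzyloxy)phenyl]methoxy}benzonitrile | N#Cc1c(OCc2ccc(OCc3ccccc3)cc2)cc(Br)cc1OCc1ccc(OCc2ccccc2)cc1 | intermediate
13 | 1-(benzyloxy)-4-ethenylbenzene | C=Cc1ccc(OCc2ccccc2)cc1 | starting material
14 | 2,6-bis{[4-(benzyloxy)phenyl]methoxy}-4-{(E)-2-[4-(benzyloxy)phenyl]ethenyl}benzonitrile | N#Cc1c(OCc2ccc(OCc3ccccc3)cc2)cc(/C=C/c2ccc(OCc3ccccc3)cc2)cc1OCc1ccc(OCc2ccccc2)cc1 | intermediate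
15 | [(2R,3S)-2-[2,4-bis(benzyloxy)phenyl]-4-{[2,4-bis(benzyloxy)phenyl]methoxy}-3-[3,5-bis(benzyloxy)phenyl]-2,3-dihydro-1-benzofuran-6-yl]lithium | [Li]c1cc(OCc2ccc(OCc3ccccc3)cc2OCc2ccccc2)c2c(c1)O[C@@H](c1ccc(OCc3ccccc3)cc1OCc1ccccc1)[C@H]2c1cc(OCc2ccccc2)cc(OCc2ccccc2)c1 | intermediate
16 | [(2R,3S)-2-[2,4-bis(benzyloxy)phenyl]-4-{[2,4-bis(benzyloxy)phenyl]methoxy}-3-[3,5-bis(benzyloxy)phenyl]-2,3-dihydro-1-benzofuran-6-yl](2,6-bis{[4-(benzyloxy)phenyl]methoxy}-4-{(E)-2-[4-(benzyloxy)phenyl]ethenyl}phenyl)methanimine | N=C(c1cc(OCc2ccc(OCc3ccccc3)cc2OCc2ccccc2)c2c(c1)O[C@@H](c1ccc(OCc3ccccc3)cc1OCc1ccccc1)[C@H]2c1cc(OCc2ccccc2)cc(OCc2ccccc2)c1)c1c(OCc2ccc(OCc3ccccc3)cc2)cc(/C=C/c2ccc(OCc3ccccc3)cc2)cc1OCc1ccc(OCc2ccccc2)cc1 | intermediate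
17 | [(2R,3S)-2-[2,4-bis(benzyloxy)phenyl]-4-{[2,4-bis(benzyloxy)phenyl]methoxy}-3-[3,5-bis(benzyloxy)phenyl]-2,3-dihydro-1-benzofuran-6-yl](2,6-bis{[4-(benzyloxy)phenyl]methoxy}-4-{(E)-2-[4-(benzyloxy)phenyl]ethenyl}phenyl)methanone hydrazone | NN=C(c1cc(OCc2ccc(OCc3ccccc3)cc2OCc2ccccc2)c2c(c1)O[C@@H](c1ccc(OCc3ccccc3)cc1OCc1ccccc1)[C@H]2c1cc(OCc2ccccc2)cc(OCc2ccccc2)c1)c1c(OCc2ccc(OCc3ccccc3)cc2)cc(/C=C/c2ccc(OCc3ccccc3)cc2)cc1OCc1ccc(OCc2ccccc2)cc1 | intermediate
18 | (2R,3S)-6-[diazo(2,6-bis{[4-(benzyloxy)phenyl]methoxy}-4-{(E)-2-[4-(benzyloxy)phenyl]ethenyl}phenyl)methyl]-2-[2,4-bis(benzyloxy)phenyl]-4-{[2,4-bis(benzyloxy)phenyl]methoxy}-3-[3,5-bis(benzyloxy)phenyl]-2,3-dihydro-1-benzofuran | [N-]=[N+]=C(c1cc(OCc2ccc(OCc3ccccc3)cc2OCc2ccccc2)c2c(c1)O[C@@H](c1ccc(OCc3ccccc3)cc1OCc1ccccc1)[C@H]2c1cc(OCc2ccccc2)cc(OCc2ccccc2)c1)c1c(OCc2ccc(OCc3ccccc3)cc2)cc(/C=C/c2ccc(OCc3ccccc3)cc2)cc1OCc1ccc(OCc2ccccc2)cc1 | intermediate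
19 | (2R,3S)-2-[4-(benzyloxy)phenyl]-4-{[4-(benzyloxy)phenyl]methoxy}-6-{(E)-2-[4-(benzyloxy)phenyl]ethenyl}-3-[(2R,3S)-2-[2,4-bis(benzyloxy)phenyl]-4-{[2,4-bis(benzyloxy)phenyl]methoxy}-3-[3,5-bis(benzyloxy)phenyl]-2,3-dihydro-1-benzofuran-6-yl]-2,3-dihydro-1-benzofuran (both rings 2,3-cis) | c1ccccc1COc1ccc(/C=C/c2cc(OCc3ccc(OCc4ccccc4)cc3)c3c(c2)O[C@@H](c2ccc(OCc4ccccc4)cc2)[C@H]3c2cc(OCc3ccc(OCc4ccccc4)cc3OCc3ccccc3)c3c(c2)O[C@@H](c2ccc(OCc4ccccc4)cc2OCc2ccccc2)[C@H]3c2cc(OCc3ccccc3)cc(OCc3ccccc3)c2)cc1 | intermediate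
20 | (2S,3S)-3-[(2S,3S)-2-(2,4-dihydroxyphenyl)-3-(3,5-dihydroxyphenyl)-4-hydroxy-2,3-dihydro-1-benzofuran-6-yl]-2-(4-hydroxyphenyl)-6-[(E)-2-(4-hydroxyphenyl)ethenyl]-2,3-dihydro-1-benzofuran-4-ol (both rings 2,3-trans) | Oc1ccc(/C=C/c2cc(O)c3c(c2)O[C@H](c2ccc(O)cc2)[C@H]3c2cc(O)c3c(c2)O[C@H](c2ccc(O)cc2O)[C@H]3c2cc(O)cc(O)c2)cc1 | target

**Totals**

Total step count: 9. Longest linear sequence: 7 steps (steps 1, 2, 3, 4, 7, 8, 9).

**Steps most likely to fail**

Step 8. The carbene is flanked by two ortho ether oxygens and the hydride donor is a 4-alkoxybenzyl ether. Hydride transfer may therefore give a long-lived oxocarbenium/rhodium-bound carbanion pair that collapses with poor facial control at C3, or the diazo compound may be consumed by azine formation. The fallback closes ring A through its O1–C2 bond instead. It sets out from 17, which is oxidised to 18 as in step 8. Sc(OTf)3-catalysed formyl C–H insertion of the diazo carbon into 4-(benzyloxy)benzaldehyde (CH2Cl2, −78 °C; addition to the aldehyde, 1,2-hydride shift, loss of N2) should give the 1,2,2-triarylethanone F1. Its doubly benzylic α-centre epimerises freely, so asymmetric transfer hydrogenation under dynamic kinetic resolution (RuCl[(S,S)-TsDPEN](p-cymene) or its mirror image, HCO2H/Et3N) should give the (2S)-1,2,2-triarylethanol F2, the two ortho oxygens of the ring B aryl group differentiating the two aryl groups on the α-carbon. Any epimer at that carbon is a diastereomer because of ring C and is removed by chromatography. TFA/C6HMe5 in CH2Cl2 at 0 °C should then cleave the two spare benzylic ethers, ionise the carbinol to the para-alkoxybenzyl cation and close ring A by attack of a freed ring B phenol (stereoconvergent, trans), while ring C equilibrates to trans, giving the all-trans hexabenzyl ether F3. Debenzylation of F3 with BCl3/C6HMe5 at −78 °C comes back to the route at 20.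

Step 9. The two cis rings may not equilibrate fully in the Lewis acid medium, or ring-opened benzylic cations may be intercepted by chloride or by the scavenger while eleven ether cleavages are still in progress. The fallback separates the two tasks and sets out from 19. Debenzylation with BCl3/C6HMe5 is run and quenched at −78 °C, where the O–C2 bonds should stay closed, to give the cis,cis octaphenol F4 (possibly mixed with partly epimerised material). A second operation with catalytic TsOH·H2O in MeCN at rt and no cation trap present then lets the free para-hydroxyl groups open both rings reversibly to protonated para-quinone methides that reclose to the trans rings, which comes back to the route at 20.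

Step 7. Addition of the bulky aryllithium to the di-ortho-substituted nitrile may be slow and then lose to conjugate addition onto the cyanostilbene or to proton transfer. The fallback unites the halves through an aldehyde and sets out from 14 and 10. DIBAL-H reduction of 14 (toluene, −78 °C, aqueous work-up) should give the benzaldehyde F5. Aryllithium 15, made from 10 as in step 7, adds to it to give the diarylmethanol F6 (mixture of carbinol epimers), and Dess–Martin periodinane oxidises this to the diaryl ketone F7. Because this 2,6-dialkoxybenzophenone resists hydrazine itself, Sc(OTf)3-catalysed condensation with 1,2-bis(tert-butyldimethylsilyl)hydrazine gives the N-silyl hydrazone F8, and TBAF in THF removes the silyl group, which comes back to the route at 17.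

**Further compounds**

F1 | step 8 | 1-[4-(benzyloxy)phenyl]-2-[(2R,3S)-2-[2,4-bis(benzyloxy)phenyl]-4-{[2,4-bis(benzyloxy)phenyl]methoxy}-3-[3,5-bis(benzyloxy)phenyl]-2,3-dihydro-1-benzofuran-6-yl]-2-(2,6-bis{[4-(benzyloxy)phenyl]methoxy}-4-{(E)-2-[4-(benzyloxy)phenyl]ethenyl}phenyl)ethan-1-one (α-centre epimerising) | O=C(c1ccc(OCc2ccccc2)cc1)C(c1cc(OCc2ccc(OCc3ccccc3)cc2OCc2ccccc2)c2c(c1)O[C@@H](c1ccc(OCc3ccccc3)cc1OCc1ccccc1)[C@H]2c1cc(OCc2ccccc2)cc(OCc2ccccc2)c1)c1c(OCc2ccc(OCc3ccccc3)cc2)cc(/C=C/c2ccc(OCc3ccccc3)cc2)cc1OCc1ccc(OCc2ccccc2)cc1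
F2 | step 8 | (2S)-1-[4-(benzyloxy)phenyl]-2-[(2R,3S)-2-[2,4-bis(benzyloxy)phenyl]-4-{[2,4-bis(benzyloxy)phenyl]methoxy}-3-[3,5-bis(benzyloxy)phenyl]-2,3-dihydro-1-benzofuran-6-yl]-2-(2,6-bis{[4-(benzyloxy)phenyl]methoxy}-4-{(E)-2-[4-(benzyloxy)phenyl]ethenyl}phenyl)ethan-1-ol (carbinol centre either way) | OC(c1ccc(OCc2ccccc2)cc1)[C@@H](c1cc(OCc2ccc(OCc3ccccc3)cc2OCc2ccccc2)c2c(c1)O[C@@H](c1ccc(OCc3ccccc3)cc1OCc1ccccc1)[C@H]2c1cc(OCc2ccccc2)cc(OCc2ccccc2)c1)c1c(OCc2ccc(OCc3ccccc3)cc2)cc(/C=C/c2ccc(OCc3ccccc3)cc2)cc1OCc1ccc(OCc2ccccc2)cc1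
F3 | step 8 | (2S,3S)-2-[4-(benzyloxy)phenyl]-6-{(E)-2-[4-(benzyloxy)phenyl]ethenyl}-3-[(2S,3S)-2-[2,4-bis(benzyloxy)phenyl]-3-[3,5-bis(benzyloxy)phenyl]-4-hydroxy-2,3-dihydro-1-benzofuran-6-yl]-2,3-dihydro-1-benzofuran-4-ol (both rings trans) | c1ccccc1COc1ccc(/C=C/c2cc(O)c3c(c2)O[C@H](c2ccc(OCc4ccccc4)cc2)[C@H]3c2cc(O)c3c(c2)O[C@H](c2ccc(OCc4ccccc4)cc2OCc2ccccc2)[C@H]3c2cc(OCc3ccccc3)cc(OCc3ccccc3)c2)cc1
F4 | step 9 | (2R,3S)-3-[(2R,3S)-2-(2,4-dihydroxyphenyl)-3-(3,5-dihydroxyphenyl)-4-hydroxy-2,3-dihydro-1-benzofuran-6-yl]-2-(4-hydroxyphenyl)-6-[(E)-2-(4-hydroxyphenyl)ethenyl]-2,3-dihydro-1-benzofuran-4-ol (both rings cis) | Oc1ccc(/C=C/c2cc(O)c3c(c2)O[C@@H](c2ccc(O)cc2)[C@H]3c2cc(O)c3c(c2)O[C@@H](c2ccc(O)cc2O)[C@H]3c2cc(O)cc(O)c2)cc1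
F5 | step 7 | 2,6-bis{[4-(benzyloxy)phenyl]methoxy}-4-{(E)-2-[4-(benzyloxy)phenyl]ethenyl}benzaldehyde | O=Cc1c(OCc2ccc(OCc3ccccc3)cc2)cc(/C=C/c2ccc(OCc3ccccc3)cc2)cc1OCc1ccc(OCc2ccccc2)cc1
F6 | step 7 | [(2R,3S)-2-[2,4-bis(benzyloxy)phenyl]-4-{[2,4-bis(benzyloxy)phenyl]methoxy}-3-[3,5-bis(benzyloxy)phenyl]-2,3-dihydro-1-benzofuran-6-yl](2,6-bis{[4-(benzyloxy)phenyl]methoxy}-4-{(E)-2-[4-(benzyloxy)phenyl]ethenyl}phenyl)methanol (carbinol epimers) | OC(c1cc(OCc2ccc(OCc3ccccc3)cc2OCc2ccccc2)c2c(c1)O[C@@H](c1ccc(OCc3ccccc3)cc1OCc1ccccc1)[C@H]2c1cc(OCc2ccccc2)cc(OCc2ccccc2)c1)c1c(OCc2ccc(OCc3ccccc3)cc2)cc(/C=C/c2ccc(OCc3ccccc3)cc2)cc1OCc1ccc(OCc2ccccc2)cc1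
F7 | step 7 | [(2R,3S)-2-[2,4-bis(benzyloxy)phenyl]-4-{[2,4-bis(benzyloxy)phenyl]methoxy}-3-[3,5-bis(benzyloxy)phenyl]-2,3-dihydro-1-benzofuran-6-yl](2,6-bis{[4-(benzyloxy)phenyl]methoxy}-4-{(E)-2-[4-(benzyloxy)phenyl]ethenyl}phenyl)methanone | O=C(c1cc(OCc2ccc(OCc3ccccc3)cc2OCc2ccccc2)c2c(c1)O[C@@H](c1ccc(OCc3ccccc3)cc1OCc1ccccc1)[C@H]2c1cc(OCc2ccccc2)cc(OCc2ccccc2)c1)c1c(OCc2ccc(OCc3ccccc3)cc2)cc(/C=C/c2ccc(OCc3ccccc3)cc2)cc1OCc1ccc(OCc2ccccc2)cc1
F8 | step 7 | N-(tert-butyldimethylsilyl)hydrazone of ketone F7 | CC(C)(C)[Si](C)(C)NN=C(c1cc(OCc2ccc(OCc3ccccc3)cc2OCc2ccccc2)c2c(c1)O[C@@H](c1ccc(OCc3ccccc3)cc1OCc1ccccc1)[C@H]2c1cc(OCc2ccccc2)cc(OCc2ccccc2)c1)c1c(OCc2ccc(OCc3ccccc3)cc2)cc(/C=C/c2ccc(OCc3ccccc3)cc2)cc1OCc1ccc(OCc2ccccc2)cc1
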